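**Plan**

- Retrosynthesis: the four O–benzyl bonds are cut first, then the O1–C8a bond of ring C, then the C2–C3 bond (C2 is a formyl carbon), then the C4–C4a acyl–aryl bond and the C8–CH2 bond of the side chain.
- Enabling feature: C8a of ring A carries O1 and lies ortho to the C4 carbonyl, so it can hold fluorine from the start and give it up to a tethered enolate oxygen.
- Forward: rings A and B are bought as benzene rings. Ring A is brominated on both sides of fluorine. One bromine is exchanged for the 3-hydroxy-3-methylbutyl chain and the other for the ring B arylacetyl group. Formylation adds C2, ring C closes by fluoride displacement, and hydrogenolysis frees the phenols.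
- Stereochemistry: the target has no stereocentre and no free double-bond geometry, so nothing has to be set.

Key step: step 8

Remark on the chemistry: the hydroxymethylene ketone is drawn as its hydrogen-bonded Z enol, which equilibrates with the formyl ketone tautomer. The carbinol carbon of the transient tetrahedral adduct in the acylation is racemic and disappears when the ketone forms.

**Route**

Step 1
Reactants: 1 2,4-dihydroxyphenylacetic acid
Product: 2 benzyl 2-[2,4-bis(benzyloxy)phenyl]acetate
Conditions: BnBr (3.3 equiv), K2CO3, DMF, 60 °C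
Reagents that add atoms: benzyl bromide, BrCc1ccccc1
Why: Williamson alkylation, in which K2CO3 ionises both phenols and the carboxylic acid so that all three oxygens are benzylated by SN2 displacement, while carbonate is too weak a base to touch the benzylic CH2.

Step 2
Reactants: 2 benzyl 2-[2,4-bis(benzyloxy)phenyl]acetate
Product: 3 2-[2,4-bis(benzyloxy)phenyl]-N-methoxy-N-methylacetamide
Conditions: MeNH(OMe)·HCl, i-PrMgCl, THF, −20 → 0 °C; 1 M HCl
Reagents that add atoms: N,O-dimethylhydroxylamine hydrochloride, CNOC.Cl
Why: Direct Weinreb amide synthesis from an ester, in which the chloromagnesium amide formed in the flask attacks the ester below 0 °C faster than the arylacetate enolises, and the benzyl ethers are inert to the Grignard reagent.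

Step 3
Reactants: 4 5-fluororesorcinol
Product: 5 1,3-bis(benzyloxy)-5-fluorobenzene
Conditions: BnBr (2.2 equiv), K2CO3, DMF, 60 °C
Reagents that add atoms: benzyl bromide, BrCc1ccccc1
Why: Williamson ether synthesis on both phenols, with the unactivated aryl fluoride not displaced by phenoxide under these conditions.

Step 4
Reactants: 5 1,3-bis(benzyloxy)-5-fluorobenzene
Product: 6 1,5-bis(benzyloxy)-2,4-dibromo-3-fluorobenzene
Conditions: NBS (2.05 equiv), MeCN, 0 °C → rt, dark
Reagents that add atoms: N-bromosuccinimide, O=C1CCC(=O)N1Br
Why: Electrophilic aromatic bromination of a resorcinol diether goes para to one alkoxy group and ortho to the other rather than at the crowded carbon between the two ethers, so both bromines should enter next to fluorine, and polar MeCN in the dark keeps NBS from benzylic radical bromination.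

Step 5
Reactants: 6 1,5-bis(benzyloxy)-2,4-dibromo-3-fluorobenzene; 7 2,2-dimethyloxetane
Product: 9 4-[4,6-bis(benzyloxy)-3-bromo-2-fluorophenyl]-2-methylbutan-2-ol, via aryllithium 8 (not isolated)
Conditions: n-BuLi (1.0 equiv), THF, −78 °C; then 7, BF3·OEt2, −78 °C; H2O
Reagents that add atoms: none
Why: Bromine–lithium exchange at −78 °C is faster than deprotonation of the benzyl ethers and gives an aryllithium too cold to lose LiF, and BF3-assisted oxetane opening by an organolithium (SN2 at the unhindered CH2, not at the quaternary carbon) should deliver the tertiary alcohol in one operation while the second bromine stays in place.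

Step 6
Reactants: 9 4-[4,6-bis(benzyloxy)-3-bromo-2-fluorophenyl]-2-methylbutan-2-ol; 3 2-[2,4-bis(benzyloxy)phenyl]-N-methoxy-N-methylacetamide
Product: 12 1-[4,6-bis(benzyloxy)-2-fluoro-3-(3-hydroxy-3-methylbutyl)phenyl]-2-[2,4-bis(benzyloxy)phenyl]ethan-1-one, via dilithio species 10 (not isolated), via tetrahedral adduct 11 (not isolated)
Conditions: n-BuLi (2.1 equiv), THF, −78 °C; then 3, −78 °C; AcOH, −78 °C
Reagents that add atoms: none
Why: The first equivalent of n-BuLi forms the lithium alkoxide and the second performs the bromine–lithium exchange, after which the Weinreb ketone synthesis stops at the ketone because the chelated tetrahedral adduct collapses only on the cold acidic quench, which also protonates any remaining aryllithium before it can eliminate LiF.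

Step 7
Reactants: 12 1-[4,6-bis(benzyloxy)-2-fluoro-3-(3-hydroxy-3-methylbutyl)phenyl]-2-[2,4-bis(benzyloxy)phenyl]ethan-1-one
Product: 13 (Z)-1-[4,6-bis(benzyloxy)-2-fluoro-3-(3-hydroxy-3-methylbutyl)phenyl]-2-[2,4-bis(benzyloxy)phenyl]-3-hydroxyprop-2-en-1-one
Conditions: HCO2Et (excess), NaH, THF, 0 °C → rt; H2O, 0 °C; AcOH
Reagents that add atoms: ethyl formate, CCOC=O
Why: Crossed Claisen condensation with the non-enolisable ethyl formate is driven by formation of the stabilised sodium enolate of the β-keto aldehyde, the short aqueous alkaline hold cleaves any formate on the tertiary hydroxyl, and acidification gives the hydrogen-bonded Z enol.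

Step 8
Reactants: 13 (Z)-1-[4,6-bis(benzyloxy)-2-fluoro-3-(3-hydroxy-3-methylbutyl)phenyl]-2-[2,4-bis(benzyloxy)phenyl]-3-hydroxyprop-2-en-1-one
Product: 15 5,7-bis(benzyloxy)-3-[2,4-bis(benzyloxy)phenyl]-8-(3-hydroxy-3-methylbutyl)-4H-chromen-4-one, via potassium enolate 14 (not isolated)
Conditions: K2CO3 (2 equiv), DMF, 80 °C
Reagents that add atoms: none
Why: K2CO3 deprotonates the acidic enol to the potassium enolate, whose formyl-derived oxygen adds to C8a to give a Meisenheimer anion with its charge on C4a, C6 and C8 and delocalised into the C4 carbonyl; loss of fluoride then restores aromaticity (addition–elimination). The closest known reaction is the base-mediated cyclisation of 2-fluoroaryl 1,3-dicarbonyl enolates to chromones. Ring C closes as a six-membered ring by attack of the tethered oxygen on an sp2 carbon of ring A (6-exo-trig with respect to the C8a=C8 bond), and no stereocentre is formed. Three selectivities are needed: oxygen rather than carbon of the ambident enolate attacks, because carbon attack would require a four-membered ring; the enolate rather than the tertiary hydroxyl attacks, because carbonate ionises only the enol, so the chroman that alkoxide attack at C8a would give should not form; and C8a rather than C5 is attacked, because fluoride is by far the better nucleofuge and makes its carbon the more electrophilic one. The benzyloxy groups at C5 and C7 stand meta to C8a and put no extra charge on the carbon under attack, while the ortho ketone stabilises the adduct.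

Step 9
Reactants: 15 5,7-bis(benzyloxy)-3-[2,4-bis(benzyloxy)phenyl]-8-(3-hydroxy-3-methylbutyl)-4H-chromen-4-one
Product: 16 2,3-dehydrokievitone hydrate
Conditions: H2 (1 atm), 10% Pd/C, EtOAc/MeOH, rt
Reagents that add atoms: none
Why: Catalytic hydrogenolysis cleaves the four benzylic C–O bonds, whereas the tertiary alcohol (two carbons from ring A, not benzylic) and the vinylogous ester double bond C2=C3 of the chromone should survive if the reaction is stopped once four equivalents of hydrogen are taken up.

**Compound list**

1 | 2,4-dihydroxyphenylacetic acid | OC(=O)Cc1ccc(O)cc1O | starting material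
2 | benzyl 2-[2,4-bis(benzyloxy)phenyl]acetate | O=C(Cc1ccc(OCc2ccccc2)cc1OCc1ccccc1)OCc1ccccc1 | intermediate
3 | 2-[2,4-bis(benzyloxy)phenyl]-N-methoxy-N-methylacetamide | CON(C)C(=O)Cc1ccc(OCc2ccccc2)cc1OCc1ccccc1 | intermediate
4 | 5-fluororesorcinol (5-fluorobenzene-1,3-diol) | Oc1cc(O)cc(F)c1 | starting material
5 | 1,3-bis(benzyloxy)-5-fluorobenzene | Fc1cc(OCc2ccccc2)cc(OCc2ccccc2)c1 | intermediate
6 | 1,5-bis(benzyloxy)-2,4-dibromo-3-fluorobenzene | Fc1c(Br)c(OCc2ccccc2)cc(OCc2ccccc2)c1Br | intermediate
7 | 2,2-dimethyloxetane | CC1(C)CCO1 | starting material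
8 | [4,6-bis(benzyloxy)-3-bromo-2-fluorophenyl]lithium (aryllithium) | [Li]c1c(F)c(Br)c(OCc2ccccc2)cc1OCc1ccccc1 | intermediate
9 | 4-[4,6-bis(benzyloxy)-3-bromo-2-fluorophenyl]-2-methylbutan-2-ol | CC(C)(O)CCc1c(F)c(Br)c(OCc2ccccc2)cc1OCc1ccccc1 | intermediate
10 | lithium 4-[4,6-bis(benzyloxy)-2-fluoro-3-lithiophenyl]-2-methylbutan-2-olate (dilithio species) | CC(C)(O[Li])CCc1c(F)c([Li])c(OCc2ccccc2)cc1OCc1ccccc1 | intermediate
11 | dilithium salt of the N-methoxy-N-methyl hemiaminal from 10 and 3 (tetrahedral adduct, racemic at the carbinol carbon) | CC(C)(O[Li])CCc1c(F)c(C(O[Li])(Cc2ccc(OCc3ccccc3)cc2OCc2ccccc2)N(C)OC)c(OCc2ccccc2)cc1OCc1ccccc1 | intermediate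
12 | 1-[4,6-bis(benzyloxy)-2-fluoro-3-(3-hydroxy-3-methylbutyl)phenyl]-2-[2,4-bis(benzyloxy)phenyl]ethan-1-one | CC(C)(O)CCc1c(F)c(C(=O)Cc2ccc(OCc3ccccc3)cc2OCc2ccccc2)c(OCc2ccccc2)cc1OCc1ccccc1 | intermediate
13 | (Z)-1-[4,6-bis(benzyloxy)-2-fluoro-3-(3-hydroxy-3-methylbutyl)phenyl]-2-[2,4-bis(benzyloxy)phenyl]-3-hydroxyprop-2-en-1-one | CC(C)(O)CCc1c(F)c(C(=O)/C(=C\O)c2ccc(OCc3ccccc3)cc2OCc2ccccc2)c(OCc2ccccc2)cc1OCc1ccccc1 | intermediate
14 | potassium (Z)-enolate of 13 (potassium enolate) | CC(C)(O)CCc1c(F)c(C(=O)/C(=C\[O-])c2ccc(OCc3ccccc3)cc2OCc2ccccc2)c(OCc2ccccc2)cc1OCc1ccccc1.[K+] | intermediate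
15 | 5,7-bis(benzyloxy)-3-[2,4-bis(benzyloxy)phenyl]-8-(3-hydroxy-3-methylbutyl)-4H-chromen-4-one | CC(C)(O)CCc1c(OCc2ccccc2)cc(OCc2ccccc2)c2c(=O)c(-c3ccc(OCc4ccccc4)cc3OCc3ccccc3)coc12 | intermediate
16 | 2,3-dehydrokievitone hydrate, 3-(2,4-dihydroxyphenyl)-5,7-dihydroxy-8-(3-hydroxy-3-methylbutyl)-4H-chromen-4-one | CC(C)(O)CCc1c(O)cc(O)c2c(=O)c(-c3ccc(O)cc3O)coc12 | target

**Step count**

Total step count: 9 steps.
Longest linear sequence: 7 steps (steps 3 to 9, from 5-fluororesorcinol 4 to 16). Steps 1 and 2 prepare the ring B amide 3.

**Steps most likely to fail**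

Step 5. The BF3-activated oxetane may ionise at its quaternary carbon or polymerise faster than the crowded aryllithium attacks its CH2 group, and BF3 may consume the aryllithium as a borate. The fallback sets out from 6 and returns at 9. Bromine–lithium exchange as before is followed by catalytic CuBr·SMe2 and 1-bromo-3-methylbut-2-ene, which should give 1,5-bis(benzyloxy)-2-bromo-3-fluoro-4-(3-methylbut-2-en-1-yl)benzene F1 by allylic substitution. Mukaiyama hydration of the trisubstituted alkene (catalytic Co(acac)2, PhSiH3, O2, i-PrOH/THF, rt) then places the hydroxyl at the tertiary carbon and gives 9. The chain carbon–carbon bond is thus made by allylation, and the oxygen arrives separately.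

Step 6. The hindered aryllithium may take a proton from the benzylic CH2 of amide 3 instead of adding to its carbonyl, which would return debrominated arene and unchanged amide. The fallback sets out from 9 and returns at 12. The same dilithio species 10 is acylated with N-methoxy-N-methylacetamide, which is less acidic and less hindered, to give 1-[4,6-bis(benzyloxy)-2-fluoro-3-(3-hydroxy-3-methylbutyl)phenyl]ethan-1-one F2. Dibenzylation of commercial 4-bromoresorcinol (BnBr, K2CO3, DMF) gives 2,4-bis(benzyloxy)-1-bromobenzene F3. Palladium-catalysed α-arylation of the methyl ketone F2 with F3 (Pd(OAc)2, XPhos, K3PO4, toluene, 90 °C) then forms the CH2–ring B bond and gives 12. The deoxybenzoin is thus assembled at the α-carbon and not at the acyl carbon.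

Step 7. Under NaH the tertiary alcohol becomes an alkoxide, which may take up a formyl group or attack the neighbouring C–F carbon to close a chroman, and the Claisen equilibrium at the crowded ketone may lie on the side of 12. The fallback sets out from 12 and returns at 13. Heating 12 with N,N-dimethylformamide dimethyl acetal (toluene, 100 °C) without added base should give (E)-1-[4,6-bis(benzyloxy)-2-fluoro-3-(3-hydroxy-3-methylbutyl)phenyl]-2-[2,4-bis(benzyloxy)phenyl]-3-(dimethylamino)prop-2-en-1-one F4. Hydrolysis of this enaminone (1 M HCl, THF, rt) exchanges the dimethylamino group for hydroxyl and gives 13.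

The ring closure of step 8 is ranked below these three because base-mediated fluoride displacement by 1,3-dicarbonyl enolates is established for chromones, and the ring ethers sit meta to the reacting carbon.

**Further compounds**

F1 | step 5 | 1,5-bis(benzyloxy)-2-bromo-3-fluoro-4-(3-methylbut-2-en-1-yl)benzene | CC(C)=CCc1c(F)c(Br)c(OCc2ccccc2)cc1OCc1ccccc1
F2 | step 6 | 1-[4,6-bis(benzyloxy)-2-fluoro-3-(3-hydroxy-3-methylbutyl)phenyl]ethan-1-one | CC(=O)c1c(F)c(CCC(C)(C)O)c(OCc2ccccc2)cc1OCc1ccccc1
F3 | step 6 | 2,4-bis(benzyloxy)-1-bromobenzene | Brc1ccc(OCc2ccccc2)cc1OCc1ccccc1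
F4 | step 7 | (E)-1-[4,6-bis(benzyloxy)-2-fluoro-3-(3-hydroxy-3-methylbutyl)phenyl]-2-[2,4-bis(benzyloxy)phenyl]-3-(dimethylamino)prop-2-en-1-one | CC(C)(O)CCc1c(F)c(C(=O)/C(=C/N(C)C)c2ccc(OCc3ccccc3)cc2OCc2ccccc2)c(OCc2ccccc2)cc1OCc1ccccc1
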